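4 questions stand on this flask, and the one worth carrying to the next flask is how much mono adduct it holds when it stops.

| setting | west | flask |
|---|---|---|
| starting material | 32 mM | 32 mM |
| reagent | 80 mM | 80.0 mM |
| capture agent | 32 mM | 32.0 mM |
| remark | the very flask that is asked about, followed so far |  |
| time |  | 6.0 d |

west run (percent of the starting material charged)

| time / h | starting material / % | mono adduct / % | double product / % |
|---|---|---|---|
| 2.50 | 72.8 | 25.5 | 1.9 |
| 4.00 | 63.8 | 33.0 | 3.5 |
| 5.00 | 58.5 | 36.5 | 4.5 |
| 8.00 | 48.8 | 43.3 | 6.6 |
| 12.0 | 40.1 | 47.6 | 7.9 |
| 20.0 | 32.1 | 50.8 | 8.1 |
| 30.0 | 26.7 | 52.0 | 7.0 |

(scatter of a reading: 0.3 percentage points)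

1. the starting material standing at 6.0 d, as a percentage of the starting material charged
2. the mono adduct standing at 6.0 d, as a percentage of the starting material charged
3. the double product standing at 6.0 d, as a percentage of the starting material charged
4. the triple product standing at 6.0 d, as a percentage of the starting material charged

- on the list of suspects stand: reagent + mono adduct -> double product; reagent + double product -> triple product; starting material + reagent -> mono adduct; 2 reagent -> self-condensation product; double product + capture agent -> trapped intermediate

Write a for the starting material and m for the mono adduct, each as a fraction of the starting material charged. Suppose, as the suspects say, that reagent makes mono adduct from starting material and then turns mono adduct into double product. The reagent then stands in both rates, so divide one by the other and both reagent and time drop out. Per unit fall of ln a, m rises by a minus s times m, which integrates to m = (a^s − a)/(1 − s).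

Read s from the last interval of the west run, where ln a falls by 0.184 while m rises 1.2 percentage points. This gives the reading s = 0.445, the selectivity factor: the second step's rate constant over the first's. Test it on an earlier reading: at 12.0 h the curve gives 47.7% against 47.6% read.

The curve has its summit at a = 23.3%, where m reaches 52.2%, and it is flat there. Now set beside this flask the neighbour charged with 54 mM of starting material. That neighbour is charged with 1.48 reagent per starting material against 2.50 in this flask, so I expect it to stop at a higher a on the same curve, yet near the same height.

The forecast gives 19%, 52%, 0.6% and 0.5%, saying “M stays near 52%”. Put its a on the curve and my own reckoning gives m = 51.8%.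

This flask gives 18.4%, 51.7%, 0.337% and 0.127%, and the forecast held.

    reagent + mono adduct → double product (k = 0.890 M⁻¹ h⁻¹)
    reagent + double product → triple product (k = 0.0320 M⁻¹ h⁻¹)
    starting material + reagent → mono adduct (k = 2.00 M⁻¹ h⁻¹)
    2 reagent → self-condensation product (k = 0.950 M⁻¹ h⁻¹)
    double product + capture agent → trapped intermediate (k = 2.40 M⁻¹ h⁻¹)

The curve at this a gives 51.7%. Mono adduct was made 3.69 times faster than it was used up at 0.203 d. At the asked time its half-life by the step into double product is 160 d, far longer than the 0.41 d at charged concentrations. On the neighbour, a stands at 31.5%, above the summit's a, where this flask's lies below it. There s gives 51.0%, and the computed result is 51.0%.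

The earlier runs and the new flask are simulated from invented constants; scatter was added.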